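**Plan**
- **Cuts.** The C8' oxygen (removed as its triflate) and the C7' silyl group are cleared first. Ring B is then opened at C5'–C6', C7'–C8' and C8'–C8a' to an aryl(methoxy)carbene chromium complex, Me3SiC≡CH and one CO ligand. Next come C4a'–C5' (aryllithium plus Cr(CO)6), the C7–C1' axis (Suzuki coupling), and N2–C1, N2–C3 and C4–C4a of the pyridine ring (ammonia, ketone, propyne).
- **Enabling feature.** Ring B (C4a', C5', C6', C7', C8', C8a') carries one substituent only, the C5' methoxy group, peri to the C4' methoxy group. A methoxycarbene carbon on C4a' maps onto C5', and the C4' methoxy group leaves C8a' as the only ortho carbon open for closure.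
- **Forward order.** The pyridine ring is closed first on 2,6-dihydroxyacetophenone, then C7 is brominated and borylated. The biaryl bond is made while only one OMe and one Me flank it, and ring B is annulated last.
- **Stereochemistry.** The target has no stereocentre. The C7–C1' axis forms without control and is obtained racemic.

Key step: step 10

Assumption: the target structure carries no descriptor for the C7–C1' axis, so the racemic mixture of atropisomers is taken as the goal.

Step 1
Reactants: 1 1-(2,6-dihydroxyphenyl)ethanone (2,6-dihydroxyacetophenone)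
Product: 2 2-acetyl-3-hydroxyphenyl trifluoromethanesulfonate
Conditions: Tf2O (1.0 equiv), pyridine, CH2Cl2, −78 → 0 °C
Reagents that add atoms: trifluoromethanesulfonic anhydride, O=S(=O)(OS(=O)(=O)C(F)(F)F)C(F)(F)F
Why: Mono-O-triflation of a symmetric resorcinol should stop cleanly, because the remaining hydroxyl is tied to the ketone by a hydrogen bond and the first triflate has made the ring electron-poor.

Step 2
Reactants: 2 2-acetyl-3-hydroxyphenyl trifluoromethanesulfonate; 3 propyne
Product: 4 1-[2-hydroxy-6-(prop-1-yn-1-yl)phenyl]ethanone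
Conditions: PdCl2(PPh3)2 (cat.), CuI (cat.), Et3N, DMF, excess propyne, sealed tube, 50 °C
Reagents that add atoms: none
Why: Sonogashira coupling: the triflate ortho to the acetyl group adds readily to zerovalent palladium, and the chelated phenol on the far side of the ketone cannot reach the alkyne.

Step 3
Reactants: 4 1-[2-hydroxy-6-(prop-1-yn-1-yl)phenyl]ethanone
Product: 6 1,3-dimethylisoquinolin-8-ol, via ketimine 5 (not isolated)
Conditions: NH3 (7 M in MeOH), sealed tube, 110 °C
Reagents that add atoms: ammonia, N
Why: Tandem imination and 6-endo-dig hydroamination of a 2-alkynylaryl ketone with ammonia is a known isoquinoline synthesis, helped here by the ortho hydroxyl that stabilises ketimine 5 and made irreversible by aromatisation.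

Step 4
Reactants: 6 1,3-dimethylisoquinolin-8-ol
Product: 7 7-bromo-1,3-dimethylisoquinolin-8-ol
Conditions: NBS (1.0 equiv, slow addition), i-Pr2NH (10 mol %), CH2Cl2, 0 °C, dark
Reagents that add atoms: N-bromosuccinimide, O=C1CCC(=O)N1Br
Why: Amine-mediated ortho-bromination of phenols: the N-bromoamine formed in situ is delivered through a hydrogen bond to the C8 hydroxyl, which the peri C1 methyl turns toward C7, so C7 should be preferred over the para site C5 as it is for 1-naphthol and quinolin-8-ol.

Step 5
Reactants: 7 7-bromo-1,3-dimethylisoquinolin-8-ol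
Product: 8 7-bromo-8-methoxy-1,3-dimethylisoquinoline
Conditions: MeI (1.1 equiv), K2CO3, acetone, rt
Reagents that add atoms: iodomethane, CI
Why: Williamson ether synthesis in which the phenoxide outruns the ring nitrogen, which is flanked by two methyl groups, when only a slight excess of MeI is used.

Step 6
Reactants: 8 7-bromo-8-methoxy-1,3-dimethylisoquinoline
Product: 9 8-methoxy-1,3-dimethyl-7-(4,4,5,5-tetramethyl-1,3,2-dioxaborolan-2-yl)isoquinoline
Conditions: B2pin2, PdCl2(dppf) (cat.), KOAc, 1,4-dioxane, 90 °C
Reagents that add atoms: bis(pinacolato)diboron, CC1(C)OB(OC1(C)C)B1OC(C)(C)C(C)(C)O1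
Why: Miyaura borylation of an aryl bromide under acetate conditions that leave the acidic C1 methyl group untouched.

Step 7
Reactants: 10 2-bromo-5-methylanisole (1-bromo-2-methoxy-4-methylbenzene)
Product: 11 1-bromo-5-iodo-2-methoxy-4-methylbenzene
Conditions: NIS, CF3CO2H (cat.), MeCN, rt
Reagents that add atoms: N-iodosuccinimide, O=C1CCC(=O)N1I
Why: Electrophilic aromatic iodination goes para to the methoxy group and ortho to the methyl group, the only activated position not wedged between two substituents, and placing iodine last avoids halogen scrambling.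

Step 8
Reactants: 9 8-methoxy-1,3-dimethyl-7-(4,4,5,5-tetramethyl-1,3,2-dioxaborolan-2-yl)isoquinoline; 11 1-bromo-5-iodo-2-methoxy-4-methylbenzene
Product: 12 7-(5-bromo-4-methoxy-2-methylphenyl)-8-methoxy-1,3-dimethylisoquinoline
Conditions: Pd(PPh3)4 (cat.), Na2CO3 (2 M aq), DME, 70 °C
Reagents that add atoms: none
Why: Suzuki–Miyaura coupling: oxidative addition to zerovalent palladium is much faster at C–I than at the electron-rich C–Br next to methoxy, and the new C7–C1' bond has only one methoxy and one methyl group as ortho neighbours at this stage.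

Step 9
Reactants: 12 7-(5-bromo-4-methoxy-2-methylphenyl)-8-methoxy-1,3-dimethylisoquinoline; 13 chromium hexacarbonyl, Cr(CO)6
Product: 16 pentacarbonyl{methoxy[2-methoxy-5-(8-methoxy-1,3-dimethylisoquinolin-7-yl)-4-methylphenyl]methylidene}chromium, via aryllithium 14 (not isolated), via lithium acylchromate 15 (not isolated)
Conditions: t-BuLi (2.0 equiv), Et2O–THF, −78 °C; Cr(CO)6, THF, −78 → 0 °C; evaporate; MeOTf (1.0 equiv), CH2Cl2, 0 °C
Reagents that add atoms: methyl trifluoromethanesulfonate, COS(=O)(=O)C(F)(F)F; tert-butyllithium, [Li]C(C)(C)C (lithium of 14 and 15 only)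
Why: Fischer carbene synthesis: bromine–lithium exchange at −78 °C is faster than deprotonation of the acidic C1 methyl group (as in the routine lithiation of bromopicolines), the methoxy-stabilised aryllithium adds to a CO ligand of Cr(CO)6, and one equivalent of the hard electrophile MeOTf caps the anionic acylate oxygen ahead of the ring nitrogen, which two methyl groups shield.

Step 10
Reactants: 16 pentacarbonyl{methoxy[2-methoxy-5-(8-methoxy-1,3-dimethylisoquinolin-7-yl)-4-methylphenyl]methylidene}chromium; 17 trimethylsilylacetylene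
Product: 19 4,5-dimethoxy-8-(8-methoxy-1,3-dimethylisoquinolin-7-yl)-7-methyl-2-(trimethylsilyl)naphthalen-1-ol, via tricarbonylchromium naphthol complex 18 (not isolated)
Conditions: Me3SiC≡CH (5 equiv), THF (concentrated), 55 °C, sealed tube, Ar; then air, Et2O, rt
Reagents that add atoms: none
Why: Heating expels one cis CO from the zerovalent chromium carbene (the C4' methoxy oxygen can hold the vacant site until the alkyne arrives), the alkyne inserts with its unsubstituted carbon bonding to the carbene carbon (C5'–C6'), and CO migration onto the new vinylcarbene carbon (C7'–C8') gives a chromium-bound vinylketene. Ring B then closes by 6π electrocyclisation of the aryl–vinyl–ketene triene (C8'–C8a'), and tautomerisation of the dienone gives the naphthol, held as the Cr(CO)3 complex 18 until air releases 19. This is the Dötz benzannulation of an aryl(methoxy)carbene complex, for which o-methoxyaryl complexes and silylacetylenes used as ethyne surrogates are established partners. Site selectivity is fixed because C4' carries methoxy and C8a' is the only ortho carbon bearing hydrogen, while alkyne orientation follows the steric rule that sets the larger SiMe3 end next to the CO-derived carbon, and any slip is erased when silicon is removed. Six-membered closure with CO insertion is favoured over five-membered closure by chromium, the methoxy donor, THF and a high alkyne concentration, and the ring nitrogen is kept off chromium by its two flanking methyl groups. No stereocentre is formed, and the C7–C1' axis, which becomes fully hindered here, is obtained racemic.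

Step 11
Reactants: 19 4,5-dimethoxy-8-(8-methoxy-1,3-dimethylisoquinolin-7-yl)-7-methyl-2-(trimethylsilyl)naphthalen-1-ol
Product: 20 4,5-dimethoxy-8-(8-methoxy-1,3-dimethylisoquinolin-7-yl)-7-methylnaphthalen-1-ol
Conditions: CF3CO2H, CH2Cl2, Ar, 0 °C → rt; NaHCO3 work-up
Reagents that add atoms: none
Why: Ipso-protodesilylation (electrophilic aromatic substitution) is fast at C7' because the ortho hydroxyl stabilises the arenium ion, and it is done before triflation since an o-silylaryl triflate would be an aryne precursor.

Step 12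
Reactants: 20 4,5-dimethoxy-8-(8-methoxy-1,3-dimethylisoquinolin-7-yl)-7-methylnaphthalen-1-ol
Product: 21 4,5-dimethoxy-8-(8-methoxy-1,3-dimethylisoquinolin-7-yl)-7-methylnaphthalen-1-yl trifluoromethanesulfonate
Conditions: PhNTf2, Et3N, DMAP (cat.), CH2Cl2, rt → reflux
Reagents that add atoms: N-phenylbis(trifluoromethanesulfonimide), O=S(=O)(N(c1ccccc1)S(=O)(=O)C(F)(F)F)C(F)(F)F
Why: Phenol triflation with the mild triflyl donor PhNTf2, chosen over Tf2O so that the isoquinoline nitrogen and its C1 methyl group are not attacked.

Step 13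
Reactants: 21 4,5-dimethoxy-8-(8-methoxy-1,3-dimethylisoquinolin-7-yl)-7-methylnaphthalen-1-yl trifluoromethanesulfonate
Product: 22 7-(4,5-dimethoxy-2-methylnaphthalen-1-yl)-8-methoxy-1,3-dimethylisoquinoline (target)
Conditions: Pd(OAc)2 (cat.), dppf, HCO2H, Et3N, DMF, 85 °C
Reagents that add atoms: none
Why: Palladium-catalysed transfer hydrogenolysis of an aryl triflate: oxidative addition, exchange of triflate for formate, loss of CO2 and C–H reductive elimination replace the C8' oxygen by hydrogen without touching the methyl ethers or the heterocycle.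

**Compound list**
1 | 1-(2,6-dihydroxyphenyl)ethanone | CC(=O)c1c(O)cccc1O | starting material
2 | 2-acetyl-3-hydroxyphenyl trifluoromethanesulfonate | CC(=O)c1c(O)cccc1OS(=O)(=O)C(F)(F)F | intermediate
3 | propyne | CC#C | starting material
4 | 1-[2-hydroxy-6-(prop-1-yn-1-yl)phenyl]ethanone | CC#Cc1cccc(O)c1C(C)=O | intermediate
5 | 2-(1-iminoethyl)-3-(prop-1-yn-1-yl)phenol (ketimine, not isolated) | CC#Cc1cccc(O)c1C(C)=N | intermediate
6 | 1,3-dimethylisoquinolin-8-ol | Cc1cc2cccc(O)c2c(C)n1 | intermediate
7 | 7-bromo-1,3-dimethylisoquinolin-8-ol | Cc1cc2ccc(Br)c(O)c2c(C)n1 | intermediate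
8 | 7-bromo-8-methoxy-1,3-dimethylisoquinoline | COc1c(Br)ccc2cc(C)nc(C)c12 | intermediate
9 | 8-methoxy-1,3-dimethyl-7-(4,4,5,5-tetramethyl-1,3,2-dioxaborolan-2-yl)isoquinoline | COc1c(B3OC(C)(C)C(C)(C)O3)ccc2cc(C)nc(C)c12 | intermediate
10 | 2-bromo-5-methylanisole | COc1cc(C)ccc1Br | starting material
11 | 1-bromo-5-iodo-2-methoxy-4-methylbenzene | COc1cc(C)c(I)cc1Br | intermediate
12 | 7-(5-bromo-4-methoxy-2-methylphenyl)-8-methoxy-1,3-dimethylisoquinoline | COc1cc(C)c(-c2ccc3cc(C)nc(C)c3c2OC)cc1Br | intermediate
13 | chromium hexacarbonyl | O=C=[Cr](=C=O)(=C=O)(=C=O)(=C=O)=C=O | starting material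
14 | [2-methoxy-5-(8-methoxy-1,3-dimethylisoquinolin-7-yl)-4-methylphenyl]lithium (not isolated) | [Li]c1cc(-c2ccc3cc(C)nc(C)c3c2OC)c(C)cc1OC | intermediate
15 | lithium pentacarbonyl[2-methoxy-5-(8-methoxy-1,3-dimethylisoquinolin-7-yl)-4-methylbenzoyl]chromate (not isolated) | [Li+].[O-]C(=[Cr](=C=O)(=C=O)(=C=O)(=C=O)=C=O)c1cc(-c2ccc3cc(C)nc(C)c3c2OC)c(C)cc1OC | intermediate
16 | pentacarbonyl{methoxy[2-methoxy-5-(8-methoxy-1,3-dimethylisoquinolin-7-yl)-4-methylphenyl]methylidene}chromium | COC(=[Cr](=C=O)(=C=O)(=C=O)(=C=O)=C=O)c1cc(-c2ccc3cc(C)nc(C)c3c2OC)c(C)cc1OC | intermediate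
17 | trimethylsilylacetylene | C#C[Si](C)(C)C | starting material
18 | tricarbonylchromium complex of 19, metal bound η6 to the new ring (bond not drawn; not isolated) | COc1cc([Si](C)(C)C)c(O)c2c(-c3ccc4cc(C)nc(C)c4c3OC)c(C)cc(OC)c12.O=C=[Cr](=C=O)=C=O | intermediate
19 | 4,5-dimethoxy-8-(8-methoxy-1,3-dimethylisoquinolin-7-yl)-7-methyl-2-(trimethylsilyl)naphthalen-1-ol | COc1cc([Si](C)(C)C)c(O)c2c(-c3ccc4cc(C)nc(C)c4c3OC)c(C)cc(OC)c12 | intermediate
20 | 4,5-dimethoxy-8-(8-methoxy-1,3-dimethylisoquinolin-7-yl)-7-methylnaphthalen-1-ol | COc1ccc(O)c2c(-c3ccc4cc(C)nc(C)c4c3OC)c(C)cc(OC)c12 | intermediate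
21 | 4,5-dimethoxy-8-(8-methoxy-1,3-dimethylisoquinolin-7-yl)-7-methylnaphthalen-1-yl trifluoromethanesulfonate | COc1ccc(OS(=O)(=O)C(F)(F)F)c2c(-c3ccc4cc(C)nc(C)c4c3OC)c(C)cc(OC)c12 | intermediate
22 | 7-(4,5-dimethoxy-2-methylnaphthalen-1-yl)-8-methoxy-1,3-dimethylisoquinoline | COc1c(-c2c(C)cc(OC)c3c(OC)cccc23)ccc2cc(C)nc(C)c12 | target

**Step count.** Total steps: 13. Longest linear sequence: 12 steps (steps 1–6 and 8–13, from 1).

**Steps most likely to fail**

**Step 10.**
- What may go wrong: the vinylketene has to close onto C8a' right beside the twisted isoquinolinyl group. CO insertion and six-membered closure may therefore be outrun by five-membered closure or by simple decay of the complex. Binding of the ring nitrogen to chromium could also stall alkyne uptake.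
- Fallback, from bromide 12 and without chromium: 12 is treated with excess lithium 2,2,6,6-tetramethylpiperidide in THF (−78 °C → rt) in the presence of 2-methoxyfuran.
  - The first equivalent of base rests on the C1 methyl group, which is reprotonated at work-up.
  - Further base removes the hydrogen between bromine and the biaryl carbon, and loss of LiBr gives 3-methoxy-5-methyl-6-(8-methoxy-1,3-dimethylisoquinolin-7-yl)-1,2-didehydrobenzene F1.
  - The C4' methoxy group polarises this aryne, so the unsubstituted furan carbon bonds to C8a' and the methoxy-bearing one to C4a'. The [4+2] adduct is 1,8-dimethoxy-5-(8-methoxy-1,3-dimethylisoquinolin-7-yl)-6-methyl-1,4-dihydro-1,4-epoxynaphthalene F2.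
  - Brief treatment with CF3CO2H in CH2Cl2 opens the bridged acetal and aromatises it, and the route is rejoined at naphthol 20.

**Step 9.**
- What may go wrong: proton transfer from the C1 methyl group to the aryllithium may compete while the sparingly soluble Cr(CO)6 is being captured. That would return debrominated material.
- Fallback, from 12 and 13, avoiding any carbanion:
  - Hydroxycarbonylation of 12 (Pd(OAc)2, Xantphos, CO, H2O, Et3N, dioxane) should give 2-methoxy-5-(8-methoxy-1,3-dimethylisoquinolin-7-yl)-4-methylbenzoic acid F3.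
  - F3 is converted under neutral conditions with 1-chloro-N,N,2-trimethylprop-1-en-1-amine into 2-methoxy-5-(8-methoxy-1,3-dimethylisoquinolin-7-yl)-4-methylbenzoyl chloride F4.
  - Separately, 13 is reduced with C8K in THF to dipotassium pentacarbonylchromate F5.
  - Acylation of F5 by F4 at −78 °C gives potassium pentacarbonyl[2-methoxy-5-(8-methoxy-1,3-dimethylisoquinolin-7-yl)-4-methylbenzoyl]chromate F6.
  - O-Methylation of F6 with one equivalent of MeOTf rejoins the route at 16.

**Step 4.**
- What may go wrong: attack of the brominating agent at the para position C5 may compete with delivery to C7, or a second bromination may follow.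
- Fallback, from 6, using a removable para block:
  - Sulfonation with H2SO4·SO3 at rt should occupy C5 and give 8-hydroxy-1,3-dimethylisoquinoline-5-sulfonic acid F7.
  - Bromination of F7 with Br2 in aqueous acetic acid can then only reach C7 and gives 7-bromo-8-hydroxy-1,3-dimethylisoquinoline-5-sulfonic acid F8.
  - Heating F8 in dilute H2SO4 brings about protodesulfonation and rejoins the route at 7.

**Further compounds**
F1 | step 10 | 3-methoxy-5-methyl-6-(8-methoxy-1,3-dimethylisoquinolin-7-yl)-1,2-didehydrobenzene (aryne) | COC1=CC(C)=C(c2ccc3cc(C)nc(C)c3c2OC)C#C1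
F2 | step 10 | 1,8-dimethoxy-5-(8-methoxy-1,3-dimethylisoquinolin-7-yl)-6-methyl-1,4-dihydro-1,4-epoxynaphthalene (racemic, axis uncontrolled) | COC12C=CC(O1)c1c(-c3ccc4cc(C)nc(C)c4c3OC)c(C)cc(OC)c12
F3 | step 9 | 2-methoxy-5-(8-methoxy-1,3-dimethylisoquinolin-7-yl)-4-methylbenzoic acid | COc1cc(C)c(-c2ccc3cc(C)nc(C)c3c2OC)cc1C(=O)O
F4 | step 9 | 2-methoxy-5-(8-methoxy-1,3-dimethylisoquinolin-7-yl)-4-methylbenzoyl chloride | COc1cc(C)c(-c2ccc3cc(C)nc(C)c3c2OC)cc1C(=O)Cl
F5 | step 9 | dipotassium pentacarbonylchromate, K2Cr(CO)5 | [K+].[K+].O=C=[Cr-2](=C=O)(=C=O)(=C=O)=C=O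
F6 | step 9 | potassium pentacarbonyl[2-methoxy-5-(8-methoxy-1,3-dimethylisoquinolin-7-yl)-4-methylbenzoyl]chromate | [K+].[O-]C(=[Cr](=C=O)(=C=O)(=C=O)(=C=O)=C=O)c1cc(-c2ccc3cc(C)nc(C)c3c2OC)c(C)cc1OC
F7 | step 4 | 8-hydroxy-1,3-dimethylisoquinoline-5-sulfonic acid | Cc1cc2c(S(=O)(=O)O)ccc(O)c2c(C)n1
F8 | step 4 | 7-bromo-8-hydroxy-1,3-dimethylisoquinoline-5-sulfonic acid | Cc1cc2c(S(=O)(=O)O)cc(Br)c(O)c2c(C)n1
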